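**Strategy.** The O1–C2 bond of the dihydrofuran ring (O1, C2, C3, C3a, C7a) is disconnected to a spiro cyclopropane (C3a, C3, C2) whose C7a ketone is the future enol ether oxygen. This exploits two features: C3a is the α-carbon of the masked C7a ketone, and as a quaternary spiro centre it blocks aromatisation of the six-membered ring while a nitrile oxide installs the cis C6–O/C7–acyl pair on a dienone. The key step is an iodide-triggered Cloke–Wilson ring expansion at the acetyl-bearing C2. In one operation it unveils the C3a=C7a–C4=C5 dienol ether and the trans C2/C3 relationship from an acetylcyclopropyl ketone.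

Key step: step 8

Remark 1: Target (benzofuran) numbering O1, C2, C3, C3a, C4–C7, C7a is used in the text for all intermediates; in spiro[2.5]octane names C1 = C3, C2 = C2, C3 = C3a, C4–C7 = C4–C7, C8 = C7a.
Remark 2: Compounds 8 and 13 are carried as both C3a (spiro) epimers and their SMILES leave C3a undefined; both epimers should converge in step 8, where C3a becomes trigonal.
Remark 3: The target is an arene hydrate with a β-hydroxy ketone; it and 14–16 are assumed to need neutral handling (buffered work-up, amine-washed silica, low temperature).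

Step 1
Reactants: 1 methyl 3-formyl-4-hydroxybenzoate
Product: 2 methyl 3-formyl-4-(pivaloyloxy)benzoate
Conditions: PivCl, Et3N, DMAP (cat.), CH2Cl2, 0 °C to rt
Reagents that add atoms: pivaloyl chloride, CC(C)(C)C(Cl)=O
Why: O-acylation of the phenol; the hindered pivalate should survive the amine catalysis of step 3 and, as an acyloxy group, keeps the aryl ring a poor donor so that the later cyclopropane is not prone to benzylic ionisation.

Step 2
Reactants: 2 methyl 3-formyl-4-(pivaloyloxy)benzoate; 3 1-(triphenyl-λ5-phosphanylidene)propan-2-one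
Product: 4 (E)-aryl enone
Conditions: toluene, 80 °C
Reagents that add atoms: none
Why: Wittig olefination with a stabilised ylide should give the (E)-enone selectively.

Step 3
Reactants: 4 (E)-aryl enone; 5 2-chlorocyclohexane-1,3-dione
Product: 6 (1R,2S)-trans spiro dione
Conditions: 9-amino(9-deoxy)epi-quinidine (20 mol %), PhCO2H (40 mol %), 2,6-lutidine (1.1 equiv), toluene, 0 °C to rt
Reagents that add atoms: none
Why: Michael-initiated ring closure under iminium/enamine catalysis, in which addition of the chlorodione carbon (future C3a) to the β-carbon sets C3 under control of the cinchona primary amine (quinidine-derived amine proposed for the (1R,2S) series, its quinine-derived pseudo-enantiomer being the alternative) and the enamine then displaces chloride in a 3-exo-tet closure that places acetyl trans to aryl.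

Step 4
Reactants: 6 (1R,2S)-trans spiro dione
Product: 7 spiro vinylogous acid
Conditions: IBX (1.5 equiv), 4-methoxypyridine N-oxide (1.5 equiv), DMSO, rt
Reagents that add atoms: none
Why: IBX α,β-dehydrogenation of a cyclohexanone; either ring ketone gives the same ene-dione, which should rest as the vinylogous acid, while the quaternary C3a excludes tautomerisation to a phenol and the acetyl group has no α,β C–H pair to lose.

Step 5
Reactants: 7 spiro vinylogous acid
Product: 8 spiro methoxy dienone (both spiro epimers)
Conditions: TMSCHN2 (1.2 equiv), toluene/MeOH 4:1, 0 °C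
Reagents that add atoms: (trimethylsilyl)diazomethane, C[Si](C)(C)C=[N+]=[N-]
Why: O-methylation of an acidic vinylogous acid with a diazoalkane; methylation at either oxygen gives the two C3a epimers of one dienone, both of which are used.

Step 6
Reactants: 9 3-phenylpropanal
Product: 10 3-phenylpropanal oxime
Conditions: NH2OH·HCl, NaOAc, EtOH/H2O, rt
Reagents that add atoms: hydroxylamine hydrochloride, Cl.NO
Why: Oxime condensation of an aldehyde, giving the nitrile oxide precursor.

Step 7
Reactants: 8 spiro methoxy dienone (both spiro epimers); 10 3-phenylpropanal oxime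
Product: 13 isoxazoline-fused spiro ketone (both spiro epimers), via hydroximoyl chloride 11 (not isolated), via nitrile oxide 12 (not isolated)
Conditions: 10 (2.5 equiv), NCS, pyridine (cat.), CHCl3, 0 °C to rt; then 8, Et3N (slow addition), 0 °C to rt
Reagents that add atoms: N-chlorosuccinimide, O=C1CCC(=O)N1Cl (chlorine carried by 11 only)
Why: Nitrile oxide 1,3-dipolar cycloaddition to the enone C6=C7 (oxygen to the β-carbon C6, carbon to C7, as for cyclic enones and reinforced by the δ-methoxy push), the hindered enol ether C4=C5 being left; suprafacial addition fixes C6–O and C7–C cis, and approach anti to the cyclopropane substituent lying over C7a (acetyl in one spiro epimer, aryl in the other) should give the same C6/C7 configuration relative to C3 in both.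

Step 8
Reactants: 13 isoxazoline-fused spiro ketone (both spiro epimers)
Product: 14 trans-2-acetyl-3-aryl dihydrofuran
Conditions: MgI2 (20 mol %), THF, 45 °C
Reagents that add atoms: none
Why: Proposed new method: iodide attacks C2, the cyclopropane carbon α to the acetyl group, with inversion and expels C3a as the magnesium dienolate of the C7a ketone (C3a–C2 is the only ring bond flanked by two carbonyl groups); the enolate oxygen O1 then displaces iodide from the α-iodo ketone in a 5-exo-tet closure that forms O1–C2 and returns the catalyst. The closest known reactions are the MgI2- and iodide-promoted openings of spiro cyclopropyl carbonyl compounds, the nucleophile-catalysed Cloke–Wilson rearrangement of acylcyclopropanes and the O-alkylative closure of the interrupted Feist–Benary reaction; new is that the acceptor–acceptor bond, not the aryl-bearing bond, is cleaved. C2 is re-formed by two inversions, that is with retention, so the trans cyclopropane becomes the 2,3-trans dihydrofuran, and any leakage can equilibrate to trans because C2 is α to the acetyl group; C3, C6 and C7 are untouched and C3a becomes trigonal, so both spiro epimers give one product. The step needs attack at C2 and not at the benzylic C3: the ortho-pivaloyloxy and meta-ester groups make the aryl ring electron-poor and hinder C3, while the acetyl group accelerates substitution at C2. It also needs the new C3a=C7a–C4=C5 dienol ether to survive, which is why only a catalytic amount of a mild iodide salt is used.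

Step 9
Reactants: 14 trans-2-acetyl-3-aryl dihydrofuran
Product: 15 tertiary alcohol pivalate
Conditions: MeMgBr (1.5 equiv), CeCl3 (1.5 equiv), THF, −78 °C; aq NaHCO3
Reagents that add atoms: methylmagnesium bromide, C[Mg]Br
Why: Organocerium 1,2-addition to the only ketone; the weakly basic reagent should avoid enolisation at C2 and leave the pivalate, benzoate and isoxazoline alone, and no stereocentre is formed because the carbinol carries two methyl groups.

Step 10
Reactants: 15 tertiary alcohol pivalate
Product: 16 free phenol isoxazoline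
Conditions: N2H4·H2O (5 equiv), THF/MeOH 3:1, 0 °C, Ar
Reagents that add atoms: none
Why: Hydrazinolysis of an aryl ester, a near-neutral acyl transfer to a strong α-nucleophile that should spare the methyl benzoate, the isoxazoline and the base-sensitive diene.

Step 11
Reactants: 16 free phenol isoxazoline
Product: 17 methyl 4-hydroxy-3-[(2R,3R,6R,7R)-6-hydroxy-2-(2-hydroxypropan-2-yl)-4-methoxy-7-(3-phenylpropanoyl)-2,3,6,7-tetrahydro-1-benzofuran-3-yl]benzoate
Conditions: SmI2 (2.5 equiv), THF, −20 °C; then pH 7 phosphate buffer, 0 °C
Reagents that add atoms: water, O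
Why: Reductive N–O cleavage of the isoxazoline by SmI2 followed by hydrolysis of the β-hydroxy imine at neutral pH should release the β-hydroxy ketone without touching C6 or C7, so the cis relationship set in step 7 is kept.

**Compound list**

1 | methyl 3-formyl-4-hydroxybenzoate | COC(=O)c1ccc(O)c(C=O)c1 | starting material
2 | methyl 4-[(2,2-dimethylpropanoyl)oxy]-3-formylbenzoate | COC(=O)c1ccc(OC(=O)C(C)(C)C)c(C=O)c1 | intermediate
3 | 1-(triphenyl-λ5-phosphanylidene)propan-2-one | CC(=O)C=P(c1ccccc1)(c1ccccc1)c1ccccc1 | starting material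
4 | methyl 4-[(2,2-dimethylpropanoyl)oxy]-3-[(1E)-3-oxobut-1-en-1-yl]benzoate | COC(=O)c1ccc(OC(=O)C(C)(C)C)c(/C=C/C(C)=O)c1 | intermediate
5 | 2-chlorocyclohexane-1,3-dione | O=C1CCCC(=O)C1Cl | starting material
6 | methyl 3-[(1R,2S)-2-acetyl-4,8-dioxospiro[2.5]octan-1-yl]-4-[(2,2-dimethylpropanoyl)oxy]benzoate (aryl and acetyl trans) | COC(=O)c1ccc(OC(=O)C(C)(C)C)c([C@H]2[C@H](C(C)=O)C23C(=O)CCCC3=O)c1 | intermediate
7 | methyl 3-[(1R,2S)-2-acetyl-4-hydroxy-8-oxospiro[2.5]octa-4,6-dien-1-yl]-4-[(2,2-dimethylpropanoyl)oxy]benzoate (vinylogous acid; spiro carbon not fixed because of tautomerism) | COC(=O)c1ccc(OC(=O)C(C)(C)C)c([C@H]2[C@H](C(C)=O)C23C(O)=CC=CC3=O)c1 | intermediate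
8 | methyl 3-[(1R,2S)-2-acetyl-4-methoxy-8-oxospiro[2.5]octa-4,6-dien-1-yl]-4-[(2,2-dimethylpropanoyl)oxy]benzoate (both epimers at the spiro carbon) | COC(=O)c1ccc(OC(=O)C(C)(C)C)c([C@H]2[C@H](C(C)=O)C23C(OC)=CC=CC3=O)c1 | intermediate
9 | 3-phenylpropanal | O=CCCc1ccccc1 | starting material
10 | 3-phenylpropanal oxime | ON=CCCc1ccccc1 | intermediate
11 | N-hydroxy-3-phenylpropanimidoyl chloride | ON=C(Cl)CCc1ccccc1 | intermediate
12 | 3-phenylpropanenitrile oxide | [O-][N+]#CCCc1ccccc1 | intermediate
13 | methyl 3-[(1R,2S)-2-acetyl-4-methoxy-8-oxospiro[2.5]oct-4-en-1-yl]-4-[(2,2-dimethylpropanoyl)oxy]benzoate carrying a 3-(2-phenylethyl)-4,5-dihydroisoxazole cis-fused across C6–C7 (ring O on C6, C=N carbon on C7; C6 and C7 configured as in the target; both epimers at the spiro carbon) | COC(=O)c1ccc(OC(=O)C(C)(C)C)c([C@H]2[C@H](C(C)=O)C23C(OC)=C[C@H]4ON=C(CCc5ccccc5)[C@H]4C3=O)c1 | intermediate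
14 | methyl 3-[(2R,3R)-2-acetyl-4-methoxy-2,3,6,7-tetrahydro-1-benzofuran-3-yl]-4-[(2,2-dimethylpropanoyl)oxy]benzoate carrying the 3-(2-phenylethyl)-4,5-dihydroisoxazole cis-fused across C6–C7 (O on C6; 2,3-trans; C6 and C7 as in the target) | COC(=O)c1ccc(OC(=O)C(C)(C)C)c([C@@H]2C3=C(O[C@H]2C(C)=O)[C@@H]2C(CCc4ccccc4)=NO[C@@H]2C=C3OC)c1 | intermediate
15 | the 2-(2-hydroxypropan-2-yl) analogue of 14 (2R,3R; pivalate retained; isoxazoline as in 14) | COC(=O)c1ccc(OC(=O)C(C)(C)C)c([C@@H]2C3=C(O[C@H]2C(C)(C)O)[C@@H]2C(CCc4ccccc4)=NO[C@@H]2C=C3OC)c1 | intermediate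
16 | methyl 4-hydroxy-3-[(2R,3R)-2-(2-hydroxypropan-2-yl)-4-methoxy-2,3,6,7-tetrahydro-1-benzofuran-3-yl]benzoate carrying the 3-(2-phenylethyl)-4,5-dihydroisoxazole cis-fused across C6–C7 (O on C6; C6 and C7 as in the target) | COC(=O)c1ccc(O)c([C@@H]2C3=C(O[C@H]2C(C)(C)O)[C@@H]2C(CCc4ccccc4)=NO[C@@H]2C=C3OC)c1 | intermediate
17 | methyl 4-hydroxy-3-[(2R,3R,6R,7R)-6-hydroxy-2-(2-hydroxypropan-2-yl)-4-methoxy-7-(3-phenylpropanoyl)-2,3,6,7-tetrahydro-1-benzofuran-3-yl]benzoate | COC(=O)c1ccc(O)c([C@@H]2C3=C(O[C@H]2C(C)(C)O)[C@H](C(=O)CCc2ccccc2)[C@H](O)C=C3OC)c1 | target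

Total step count: 11. Longest linear sequence: 10 steps (steps 1–5 and 7–11).

**Steps most likely to fail**

1. Step 8 (Proposed new method). Iodide may instead attack the benzylic C3, giving regiochemical leakage to the 2-aryl-3-acetyl isomer, or the magnesium salt may assist ionisation of the C6–O bond of the product and so cause aromatisation. The fallback uses known chemistry, sets out from 13 and comes back at 15; it moves the ring expansion to a zerovalent nickel π-allyl, where ionisation can only occur at the allylic C2. Methyl addition to the acetyl group of 13 (MeMgBr, CeCl3, THF, −78 °C) should give the cyclopropyl dimethyl carbinol F1. Dehydration with methyl N-(triethylammoniumsulfonyl)carbamate (benzene, 50 °C) should give the isopropenyl vinylcyclopropane F2. The known rearrangement of 1-acyl-2-vinylcyclopropanes with Ni(cod)2 and PPh3 (THF, rt) should give the trans-2-isopropenyl dihydrofuran F3. Mukaiyama hydration of the 1,1-disubstituted alkene (Mn(dpm)3, PhSiH3, O2, iPrOH, 0 °C) then returns to 15; its chemoselectivity over the ring diene is the weak point of this branch.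

2. Step 7. The dipole may add to the enol ether C4=C5, add with reversed regiochemistry, or discriminate the two faces poorly. The fallback sets out from 8 and comes back at 13; it builds the isoxazoline stepwise so that connectivity is fixed by construction and the cis relationship by ring fusion. α-Iodination of the enone (I2, pyridine, CH2Cl2, rt) should give the 7-iodo dienone F4. Nozaki–Hiyama–Kishi coupling with 9 (CrCl2, NiCl2 cat., DMF, rt) should give the allylic alcohol F5. Dess–Martin oxidation (NaHCO3, CH2Cl2, 0 °C) should give the 7-acyl dienone F6. Hydroxylamine (NH2OH·HCl, NaOAc, EtOH, 0 °C to rt) should condense at the side-chain ketone to the oxime F7, whose oxygen adds to C6 (5-endo oxa-Michael, anti to the cyclopropane substituent over C7a) to give 13.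

3. Step 11. Acid- or base-promoted loss of the C6 hydroxyl with aromatisation, or retro-aldol cleavage, may occur while trivalent samarium and liberated ammonia are present. The fallback sets out from 16 and comes back at 17. The unmasking is changed from outer-sphere electron transfer with a separate hydrolysis to an inner-sphere molybdenum-mediated N–O cleavage with water present from the start (Mo(CO)6, MeCN/H2O 10:1, 60 °C); no oxophilic lanthanide salt is formed and the imine is hydrolysed as it is released.

Further compounds
F1 | step 8 | methyl 3-[(1R,2S)-2-(2-hydroxypropan-2-yl)-4-methoxy-8-oxospiro[2.5]oct-4-en-1-yl]-4-[(2,2-dimethylpropanoyl)oxy]benzoate with the isoxazoline of 13 (both spiro epimers) | COC(=O)c1ccc(OC(=O)C(C)(C)C)c([C@H]2[C@H](C(C)(C)O)C23C(OC)=C[C@H]4ON=C(CCc5ccccc5)[C@H]4C3=O)c1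
F2 | step 8 | the 2-(prop-1-en-2-yl) analogue of F1 (vinylcyclopropane; both spiro epimers) | COC(=O)c1ccc(OC(=O)C(C)(C)C)c([C@H]2[C@H](C(C)=C)C23C(OC)=C[C@H]4ON=C(CCc5ccccc5)[C@H]4C3=O)c1
F3 | step 8 | the trans-2-(prop-1-en-2-yl) analogue of 14 | COC(=O)c1ccc(OC(=O)C(C)(C)C)c([C@@H]2C3=C(O[C@H]2C(C)=C)[C@@H]2C(CCc4ccccc4)=NO[C@@H]2C=C3OC)c1
F4 | step 7 | the 7-iodo derivative of 8 (both spiro epimers) | COC(=O)c1ccc(OC(=O)C(C)(C)C)c([C@H]2[C@H](C(C)=O)C23C(OC)=CC=C(I)C3=O)c1
F5 | step 7 | the 7-(1-hydroxy-3-phenylpropyl) derivative of 8 (carbinol configuration open) | COC(=O)c1ccc(OC(=O)C(C)(C)C)c([C@H]2[C@H](C(C)=O)C23C(OC)=CC=C(C(O)CCc4ccccc4)C3=O)c1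
F6 | step 7 | the 7-(3-phenylpropanoyl) derivative of 8 | COC(=O)c1ccc(OC(=O)C(C)(C)C)c([C@H]2[C@H](C(C)=O)C23C(OC)=CC=C(C(=O)CCc4ccccc4)C3=O)c1
F7 | step 7 | the side-chain oxime of F6 | COC(=O)c1ccc(OC(=O)C(C)(C)C)c([C@H]2[C@H](C(C)=O)C23C(OC)=CC=C(C(CCc4ccccc4)=NO)C3=O)c1
F0 | step 11 | none | none
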